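The data come from a simulation from invented constants; noise was put on by code.

Easy step first: count the reagent, 20.0 mM in this flask against 20 mM of starting material and 40.0 mM of second substrate.

common to all: free catalyst 28 µM
- red: starting material 20 mM; second substrate 40 mM; reagent 20 mM; temperature 100 °C; the very flask that is asked about, followed so far
- grey: starting material 13 mM; second substrate 40 mM; reagent 20 mM; temperature 95 °C; run made earlier
- flask: starting material 20 mM; second substrate 40.0 mM; reagent 20.0 mM; temperature 100 °C; time 8.0 d

| run | time / h | target / % | starting material / % |
|---|---|---|---|
| red | 15.0 | 30 | 70 |
| red | 40.0 | 45 | 59 |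
| red | 72.0 | 46 | 60 |
| red | 120 | 44 | 55 |
| grey | 2.50 | 7 | 93 |
| grey | 8.00 | 18 | 80 |
| grey | 12.0 | 26 | 75 |
| grey | 20.0 | 36 | 65 |

(scatter of a reading: 1.5 percentage points)

- alpha: at 8.0 d raise the temperature by 10 K, then wait 8.0 d
- zeta: change nothing and wait 8.0 d more
- beta: at 8.0 d take out 90% of the target then present, then wait 8.0 d
- eta: at 8.0 d add reagent, 100% of the amount charged, then wait 8.0 d
- epsilon: at 8.0 d add free catalyst, 100% of the amount charged, then wait 8.0 d

- target taken out counts as made
- additions bring no volume worth counting

1. target, in percent of the starting material first charged, at 8.0 d
2. which option adds most target ("none" when 2 percentage points or less is all one gets) (alpha / zeta / beta / eta / epsilon / none)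
3. target present, with what was taken out counted in, in percent of the starting material first charged, after alpha
4. target present, with what was taken out counted in, in percent of the starting material first charged, after eta

Two chemists read the red run. Its target stands at 45%, 46% and 44% from 40.0 h to 120 h, with 55% of the starting material still there at the last reading. The first chemist calls that an equilibrium: target and starting material add up to about the charge, so taking target out should pull more across, while heat and reagent should do little.

The second chemist writes a reagent balance, taking the reagent as the limiting reagent. Each target costs one reagent, and the rest of the reagent goes with second substrate. The mean of those three red readings gives a reagent share, target made per reagent charged, of 45.0%, which is below the full charge. The first chemist answers that no reading shows the reagent gone, and that is fair. The balance then puts 11.0 mM of starting material and 29.0 mM of second substrate in red at the stall.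

The second chemist's rule, for reagent meeting given amounts of starting material and second substrate, is that the reagent share equals preference times starting material, divided by that same product plus second substrate. Red's charges give a preference of 1.64, a reading of the selectivity factor. With equal charges of reagent and starting material, the second chemist commits to 45.0% at 8.0 d. A fresh dose in option eta meets the leftovers, so its share is 38.3%, a gain of 38 percentage points and a total of 83.3%. That total holds the leftovers at their amounts at the moment of the dose, so it is a rough figure. The options without reagent should add about nothing, so the second chemist picks eta.

The forecast, on the first chemist's side, gives 45%, beta, 46% after alpha and 46% after eta: “removing target is the best bet”.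

The flask gives 44.0% at 8.0 d. Option eta adds 35 points and reaches 79.2%, beta adds 0 points, and alpha leaves 44.0%. The first chemist's reversibility stands in the two steps below in which free catalyst binds, and these do run both ways.

    starting material + free catalyst ⇌ catalyst intermediate A (K = 87.3 M⁻¹, k = 9330 M⁻¹ h⁻¹, Ea = 74.0 kJ mol⁻¹, ΔH = −7.00 kJ mol⁻¹)
    reagent + catalyst intermediate A → free catalyst + target (k = 2450 M⁻¹ h⁻¹, Ea = 67.0 kJ mol⁻¹)
    second substrate + free catalyst ⇌ catalyst intermediate B (K = 24.0 M⁻¹, k = 1760 M⁻¹ h⁻¹, Ea = 59.0 kJ mol⁻¹, ΔH = −88.0 kJ mol⁻¹)
    reagent + catalyst intermediate B → free catalyst + second product (k = 7970 M⁻¹ h⁻¹, Ea = 73.0 kJ mol⁻¹)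
    free catalyst + target → spent catalyst (k = 0.893 M⁻¹ h⁻¹, Ea = 67.0 kJ mol⁻¹)
    (constants at 100 °C)

At 192 h this flask holds reagent at 0%, with 8.81 mM of target and 11.2 mM of second product. At 100 °C reagent's rate constant with catalyst intermediate B is 3.25 times that with catalyst intermediate A.

For the neighbour with 24 mM of second substrate, the preference 1.64 gives 57.7% target. That neighbour gives 55.3%, with reagent at 0.0276%.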